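Which set-up gives the most product, and how much does the dying catalyst cost the short tank, winter?

the same everywhere: starting material 0.013 M; free catalyst 0.3 mol%
- dusk: time 20 s; plug flow through a tube for 20 s, no back-mixing
- winter: a single well-mixed tank run continuously and read at steady state, 20 s in it on average
- midnight: a single well-mixed tank run continuously and read at steady state, 200 s in it on average
- autumn: time 20 s; everything together in a closed stirred flask, run for 20 s

- the set-up with the highest amount of product at the outlet or at the end, in percent of the starting material put in ("none" if the first two lie within 2 percentage points) (dusk / winter / midnight / autumn / none)
- amount of product at the outlet or at the end, in percent of the starting material put in, dusk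
- amount of product at the outlet or at the end, in percent of the starting material put in, winter
- amount of product at the outlet or at the end, in percent of the starting material put in, midnight
- amount of product at the outlet or at the end, in percent of the starting material put in, autumn

Starting material meeting free catalyst gives catalyst intermediate at 6300 L mol⁻¹ s⁻¹ or spent catalyst at 13 L mol⁻¹ s⁻¹, and the intermediate releases product and free catalyst at 68 s⁻¹. The two branches share one encounter, so one catalyst dies per 485 intermediates (the selectivity factor). Multiplied by the loading, this gives the catalyst capacity 145%: the reckoned conversion, as a share of the charge, at which the count of live catalyst reaches zero. The live share of the catalyst, free catalyst and catalyst intermediate counted together, is therefore close to one minus conversion over capacity.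

I bracket winter by hand. Let u be c(starting material) over 0.013 M. With the catalyst intermediate at steady state, conversion equals M·L·u/(1 + K·u), with L the live share, M = 4.91 and K = 1.20. With L at 1, conversion reaches a ceiling of 79.8%. Putting that back in gives L = 45.1% and a floor of 59.9%. The floor gives L = 58.8% and a new ceiling of 67.5%. That ceiling gives L = 53.6% and a new floor of 64.9%. Product trails conversion by at most the loading, 0.3 mol%.

The forecast names midnight, with 94% there, 85.4% for dusk and 85.4% for autumn. For winter it gives 65.4%, inside my bracket, and it says that tank “suffers from running at the low outlet concentration”.

The simulation gives midnight as best, with 94.0%, against 85.5% for dusk, 85.5% for autumn and 65.5% for winter.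

    starting material + free catalyst → spent catalyst (k1 = 13 L mol⁻¹ s⁻¹)
    starting material + free catalyst → catalyst intermediate (k2 = 6300 L mol⁻¹ s⁻¹)
    catalyst intermediate → free catalyst + product (k3 = 68 s⁻¹)

The winter value of 65.5% lies inside the bracket, and with the step to spent catalyst struck out the winter tank gives 79.8%. What I watch in a repeat is the live share at the outlet. Taking product as conversion, the capacity gives winter a live share of 54.8%. By the same count the midnight tank, at 94.0%, stands at 64.8% of the capacity, a reckoned live share of 35.2%.

(The constants used here were drawn at random within sensible limits.)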